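**Retrosynthetic overview**
- The ten-membered ring is closed last at C6–C7 by a light-driven, chromium-catalysed intramolecular allylation of an enal by an α-(bromomethyl)butenolide; this also creates the α-methylene lactone and sets C6 and C7 from C8.
- The butenolide (first ring) comes from the C8 vinyl carbinol by acylation with 2-(bromomethyl)acrylic acid and ring-closing metathesis.
- C4=C5 comes from an E-selective Wittig reaction of an α-alkylated stabilised ylide with glyoxal mono(dimethyl acetal); the ester carbon becomes C15 (reduced, then acylated with the silylated hydroxytiglic acid) and the acetal carbon becomes C6.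
- The E C1=C10 alkene comes from zirconium-catalysed methylalumination of a terminal alkyne; C2–C3 come from ethylene oxide.
- C8 is bought in (S)-epichlorohydrin (acetylide opening, then sulfonium-ylide vinylation).

Assumption: germacranolide numbering is used (ring C1–C10, lactone C11–C13 closed to O on C8, CH3 C14 on C10, CH2O C15 on C4); read this way the target is 6R,7S,8S, with an E C1=C10 bond and C3 cis to C6 across C4=C5.

**Step 1**
Reactants: 1 (tert-butyldimethylsilyloxy)acetaldehyde; 2 2-(diethoxyphosphoryl)propanoic acid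
Product: 4 (2E)-4-[(tert-butyldimethylsilyl)oxy]-2-methylbut-2-enoic acid, via dilithiated phosphonate 3 (not isolated)
Conditions: 2, n-BuLi (2.05 equiv), THF, −78 to 0 °C; then 1, −78 °C to rt; cold dilute HCl to pH 4
Reagents that add atoms: none
Why: Horner–Wadsworth–Emmons olefination of the phosphonate carboxylate dianion gives the α-methyl (E)-enoic acid directly, so no ester hydrolysis is needed and no stereocentre is formed.

**Step 2**
Reactants: 5 (S)-epichlorohydrin; 6 acetylene
Product: 8 (2S)-1-chloropent-4-yn-2-ol, via lithium acetylide 7 (not isolated)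
Conditions: 6, n-BuLi, THF, −78 °C; BF3·OEt2; then 5, −78 °C; aq. NH4Cl
Reagents that add atoms: none
Why: BF3-promoted opening of a terminal epoxide by a lithium acetylide (Yamaguchi–Hirao alkynylation) occurs only at the unsubstituted CH2, so the bought stereocentre (future C8) is untouched and the chloride is kept for the next step.

**Step 3**
Reactants: 8 (2S)-1-chloropent-4-yn-2-ol
Product: 10 (3S)-hex-1-en-5-yn-3-ol, via epoxide 9 (not isolated)
Conditions: trimethylsulfonium iodide (5 equiv), n-BuLi (4.8 equiv), THF, −10 °C to rt; aq. NH4Cl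
Reagents that add atoms: trimethylsulfonium iodide, C[S+](C)C.[I-]
Why: The sulfonium ylide closes the chlorohydrin to the terminal epoxide, opens it at CH2 and a further equivalent eliminates dimethyl sulfide (one-carbon epoxide-to-allylic-alcohol homologation), leaving the carbinol centre unchanged.

**Step 4**
Reactants: 10 (3S)-hex-1-en-5-yn-3-ol; 11 ethylene oxide
Product: 14 (3S,5E)-5-methylocta-1,5-diene-3,8-diol, via alkenylalane 12 (not isolated), via lithium alanate 13 (not isolated)
Conditions: AlMe3 (3 equiv), Cp2ZrCl2 (25 mol %), CH2Cl2, 0 °C to rt; volatiles removed; THF, n-BuLi, −78 °C; then 11, −78 to 0 °C; aq. potassium sodium tartrate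
Reagents that add atoms: trimethylaluminium, C[Al](C)C
Why: Zirconium-catalysed Negishi methylalumination adds CH3 and Al syn across the terminal alkyne with CH3 on the internal carbon, which fixes the E C1=C10 alkene, and the derived alanate opens ethylene oxide with retention of that geometry.

**Step 5**
Reactants: 14 (3S,5E)-5-methylocta-1,5-diene-3,8-diol
Product: 15 (3S,5E)-8-iodo-5-methylocta-1,5-dien-3-ol
Conditions: I2 (1.1 equiv), PPh3 (1.1 equiv), imidazole (1.5 equiv), CH2Cl2, −20 to 0 °C
Reagents that add atoms: iodine, II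
Why: Appel-type iodination (Garegg–Samuelsson conditions) converts the unhindered primary alcohol much faster than the secondary allylic one, so one equivalent of reagent gives the primary iodide.

**Step 6**
Reactants: 15 (3S,5E)-8-iodo-5-methylocta-1,5-dien-3-ol; 16 ethyl (triphenylphosphoranylidene)acetate; 17 2,2-dimethoxyacetaldehyde
Product: 20 ethyl (2E)-2-[(3E,6S)-6-hydroxy-4-methylocta-3,7-dien-1-yl]-4,4-dimethoxybut-2-enoate, via phosphonium iodide 18 (not isolated), via alkylated ylide 19 (not isolated)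
Conditions: 16 (2.2 equiv), MeCN, 80 °C, 24 h; then 17, CH2Cl2, rt
Reagents that add atoms: none
Why: C-alkylation of the stabilised ylide and transylidation by the second equivalent give the α-alkyl ylide, whose Wittig reaction with the aldehyde is E-selective (ester trans to the acetal carbon), which is the C4=C5 geometry of the target with C15 and C6 already differentiated as ester and acetal.

**Step 7**
Reactants: 20 ethyl (2E)-2-[(3E,6S)-6-hydroxy-4-methylocta-3,7-dien-1-yl]-4,4-dimethoxybut-2-enoate
Product: 21 (2E)-2-[(3E,6S)-6-hydroxy-4-methylocta-3,7-dien-1-yl]-4,4-dimethoxybut-2-en-1-ol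
Conditions: i-Bu2AlH (4 equiv), CH2Cl2, −78 °C; aq. potassium sodium tartrate
Reagents that add atoms: none
Why: i-Bu2AlH reduces the conjugated ester 1,2 to the allylic alcohol at low temperature without touching the acetal, the alkenes or the alkene geometry.

**Step 8**
Reactants: 21 (2E)-2-[(3E,6S)-6-hydroxy-4-methylocta-3,7-dien-1-yl]-4,4-dimethoxybut-2-en-1-ol; 4 (2E)-4-[(tert-butyldimethylsilyl)oxy]-2-methylbut-2-enoic acid
Product: 22 (2E)-2-[(3E,6S)-6-hydroxy-4-methylocta-3,7-dien-1-yl]-4,4-dimethoxybut-2-en-1-yl (2E)-4-[(tert-butyldimethylsilyl)oxy]-2-methylbut-2-enoate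
Conditions: 4 (1.05 equiv), EDC·HCl (1.1 equiv), DMAP (10 mol %), CH2Cl2, −10 to 0 °C
Reagents that add atoms: none
Why: Steglich (carbodiimide) esterification with a limiting amount of acid acylates the primary allylic alcohol in preference to the more hindered secondary allylic alcohol.

**Step 9**
Reactants: 22 the mono-ester named in step 8; 23 2-(bromomethyl)prop-2-enoic acid
Product: 24 (3S,5E,9E)-9-({[(2E)-4-[(tert-butyldimethylsilyl)oxy]-2-methylbut-2-enoyl]oxy}methyl)-11,11-dimethoxy-5-methylundeca-1,5,9-trien-3-yl 2-(bromomethyl)prop-2-enoate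
Conditions: 23 (1.5 equiv), DCC (1.5 equiv), DMAP (5 mol %), CH2Cl2, −20 to 0 °C
Reagents that add atoms: none
Why: Steglich esterification of the remaining secondary alcohol proceeds with retention at C8, and low temperature with little DMAP keeps the allylic bromide intact.

**Step 10**
Reactants: 24 the bromomethylacrylate named in step 9
Product: 25 (2E)-2-{(3E)-5-[(2S)-4-(bromomethyl)-5-oxo-2,5-dihydrofuran-2-yl]-4-methylpent-3-en-1-yl}-4,4-dimethoxybut-2-en-1-yl (2E)-4-[(tert-butyldimethylsilyl)oxy]-2-methylbut-2-enoate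
Conditions: second-generation Grubbs catalyst RuCl2(=CHPh)(PCy3)(H2IMes) (7 mol %), toluene (5 mM), 80 °C
Reagents that add atoms: none
Why: Ring-closing metathesis between the terminal vinyl group and the 1,1-disubstituted acrylate closes the five-membered butenolide with loss of ethene, while the trisubstituted alkenes are too hindered to react and C8 is not involved.

**Step 11**
Reactants: 25 the silyl acetal butenolide named in step 10
Product: 26 (2E)-2-{(3E)-5-[(2S)-4-(bromomethyl)-5-oxo-2,5-dihydrofuran-2-yl]-4-methylpent-3-en-1-yl}-4-oxobut-2-en-1-yl (2E)-4-hydroxy-2-methylbut-2-enoate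
Conditions: TsOH·H2O (10 mol %), acetone/H2O (10:1), rt, 4 h; used at once
Reagents that add atoms: water, O
Why: Mild aqueous acid hydrolyses the allylic dimethyl acetal to the enal and cleaves the primary silyl ether in the same operation, under conditions too mild to isomerise C4=C5 or ionise the allylic bromide.

**Step 12**
Reactants: 26 the bromo enal named in step 11
Product: 28 [(3aS,4R,5E,9E,11aS)-4-hydroxy-10-methyl-3-methylidene-2-oxo-2,3,3a,4,7,8,11,11a-octahydrocyclodeca[b]furan-6-yl]methyl (2E)-4-hydroxy-2-methylbut-2-enoate, via allylchromium 27 (not isolated)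
Conditions: CrCl2 (15 mol %), 2,4,5,6-tetrakis(carbazol-9-yl)isophthalonitrile (4CzIPN, 2 mol %), Hantzsch ester (diethyl 2,6-dimethyl-1,4-dihydropyridine-3,5-dicarboxylate, 1.5 equiv), THF/DMF (9:1), 26 added by syringe pump to 2 mM, 450 nm LEDs, 25 °C
Reagents that add atoms: none
Why: Proposed new method: the excited photocatalyst is reductively quenched by the Hantzsch ester and its radical anion returns trivalent chromium to divalent chromium, two of which turn the activated allylic bromide into the 2-carbonyl allylchromium 27; this adds 1,2 to the tethered enal through its γ-carbon C7 in a Zimmerman–Traxler chair with the ring-fixed E-type C8 substituent and the enal residue both equatorial, so C6–C7 forms anti to C9 on the butenolide (trans-fused lactone, 7S), the C6 hydroxyl is anti to C8 (6R) and the alkene shifts to the exocyclic α-methylene position, the oxidised Hantzsch ester protonating the chromium alkoxide to close the cycle; the closest known reactions are stoichiometric CrCl2 Nozaki–Hiyama–Kishi macrocyclisations of allylic bromides and intermolecular dual photoredox/chromium allylations of aldehydes, neither shown for closing a medium ring or with a bromomethyl butenolide.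

**Compound list**
1 | (tert-butyldimethylsilyloxy)acetaldehyde | O=CCO[Si](C)(C)C(C)(C)C | starting material
2 | 2-(diethoxyphosphoryl)propanoic acid | CCOP(=O)(OCC)C(C)C(=O)O | starting material
3 | dilithium salt of 2 (carboxylate and phosphonate carbanion) | [Li+].[Li+].CCOP(=O)(OCC)[C-](C)C(=O)[O-] | intermediate
4 | (2E)-4-[(tert-butyldimethylsilyl)oxy]-2-methylbut-2-enoic acid | O=C(O)/C(C)=C/CO[Si](C)(C)C(C)(C)C | intermediate
5 | (S)-epichlorohydrin, (2S)-2-(chloromethyl)oxirane | ClC[C@@H]1CO1 | starting material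
6 | acetylene | C#C | starting material
7 | lithium acetylide | [Li]C#C | intermediate
8 | (2S)-1-chloropent-4-yn-2-ol | ClC[C@@H](O)CC#C | intermediate
9 | (2S)-2-(prop-2-yn-1-yl)oxirane | C#CC[C@H]1CO1 | intermediate
10 | (3S)-hex-1-en-5-yn-3-ol | C=C[C@@H](O)CC#C | intermediate
11 | ethylene oxide | C1CO1 | starting material
12 | [(1E,4S)-4-(dimethylalumanyloxy)-2-methylhexa-1,5-dien-1-yl]dimethylalumane | C=C[C@@H](O[Al](C)C)C/C(C)=C/[Al](C)C | intermediate
13 | lithium butyl[(1E,4S)-4-(dimethylalumanyloxy)-2-methylhexa-1,5-dien-1-yl]dimethylaluminate | [Li+].C=C[C@@H](O[Al](C)C)C/C(C)=C/[Al-](C)(C)CCCC | intermediate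
14 | (3S,5E)-5-methylocta-1,5-diene-3,8-diol | C=C[C@@H](O)C/C(C)=C/CCO | intermediate
15 | (3S,5E)-8-iodo-5-methylocta-1,5-dien-3-ol | C=C[C@@H](O)C/C(C)=C/CCI | intermediate
16 | ethyl (triphenylphosphoranylidene)acetate | CCOC(=O)C=P(c1ccccc1)(c1ccccc1)c1ccccc1 | starting material
17 | 2,2-dimethoxyacetaldehyde | COC(OC)C=O | starting material
18 | [(5E,8S)-1-ethoxy-8-hydroxy-6-methyl-1-oxodeca-5,9-dien-2-yl]triphenylphosphonium iodide | [I-].C=C[C@@H](O)C/C(C)=C/CCC(C(=O)OCC)[P+](c1ccccc1)(c1ccccc1)c1ccccc1 | intermediate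
19 | ethyl (5E,8S)-8-hydroxy-6-methyl-2-(triphenylphosphoranylidene)deca-5,9-dienoate | C=C[C@@H](O)C/C(C)=C/CCC(C(=O)OCC)=P(c1ccccc1)(c1ccccc1)c1ccccc1 | intermediate
20 | ethyl (2E)-2-[(3E,6S)-6-hydroxy-4-methylocta-3,7-dien-1-yl]-4,4-dimethoxybut-2-enoate | C=C[C@@H](O)C/C(C)=C/CC/C(C(=O)OCC)=C\C(OC)OC | intermediate
21 | (2E)-2-[(3E,6S)-6-hydroxy-4-methylocta-3,7-dien-1-yl]-4,4-dimethoxybut-2-en-1-ol | C=C[C@@H](O)C/C(C)=C/CC/C(CO)=C\C(OC)OC | intermediate
22 | (2E)-2-[(3E,6S)-6-hydroxy-4-methylocta-3,7-dien-1-yl]-4,4-dimethoxybut-2-en-1-yl (2E)-4-[(tert-butyldimethylsilyl)oxy]-2-methylbut-2-enoate | C=C[C@@H](O)C/C(C)=C/CC/C(COC(=O)/C(C)=C/CO[Si](C)(C)C(C)(C)C)=C\C(OC)OC | intermediate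
23 | 2-(bromomethyl)prop-2-enoic acid | C=C(CBr)C(=O)O | starting material
24 | (3S,5E,9E)-9-({[(2E)-4-[(tert-butyldimethylsilyl)oxy]-2-methylbut-2-enoyl]oxy}methyl)-11,11-dimethoxy-5-methylundeca-1,5,9-trien-3-yl 2-(bromomethyl)prop-2-enoate | C=C[C@@H](OC(=O)C(=C)CBr)C/C(C)=C/CC/C(COC(=O)/C(C)=C/CO[Si](C)(C)C(C)(C)C)=C\C(OC)OC | intermediate
25 | (2E)-2-{(3E)-5-[(2S)-4-(bromomethyl)-5-oxo-2,5-dihydrofuran-2-yl]-4-methylpent-3-en-1-yl}-4,4-dimethoxybut-2-en-1-yl (2E)-4-[(tert-butyldimethylsilyl)oxy]-2-methylbut-2-enoate | BrCC1=C[C@H](C/C(C)=C/CC/C(COC(=O)/C(C)=C/CO[Si](C)(C)C(C)(C)C)=C\C(OC)OC)OC1=O | intermediate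
26 | (2E)-2-{(3E)-5-[(2S)-4-(bromomethyl)-5-oxo-2,5-dihydrofuran-2-yl]-4-methylpent-3-en-1-yl}-4-oxobut-2-en-1-yl (2E)-4-hydroxy-2-methylbut-2-enoate | BrCC1=C[C@H](C/C(C)=C/CC/C(COC(=O)/C(C)=C/CO)=C\C=O)OC1=O | intermediate
27 | dichlorochromium allyl derived from 26 (Cr on the former CH2Br carbon, trivalent chromium) | Cl[Cr](Cl)CC1=C[C@H](C/C(C)=C/CC/C(COC(=O)/C(C)=C/CO)=C\C=O)OC1=O | intermediate
28 | [(3aS,4R,5E,9E,11aS)-4-hydroxy-10-methyl-3-methylidene-2-oxo-2,3,3a,4,7,8,11,11a-octahydrocyclodeca[b]furan-6-yl]methyl (2E)-4-hydroxy-2-methylbut-2-enoate (CNP0326626.2) | C=C1C(=O)O[C@H]2C/C(C)=C/CC/C(COC(=O)/C(C)=C/CO)=C\[C@@H](O)[C@H]12 | target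

**Step count**
Total: 12 steps. Longest linear sequence: 11 steps (steps 2 to 12, from (S)-epichlorohydrin); step 1 is a one-step side branch.

**Steps most likely to fail**

Step 12 (the proposed new ring closure). Possible failures are reduction of the bromide without C–C bond formation, oligomers, or the cis-fused or 6-epi diastereomer. The fallback sets out from 25 and returns at 28. Only the acetal of 25 is hydrolysed (oxalic acid on wet silica gel, CH2Cl2, rt; the silyl ether survives) to give the silyl-protected bromo enal F1. The ring is then closed by the established thermal Nozaki–Hiyama–Kishi macrocyclisation with stoichiometric CrCl2 (6 equiv, THF/DMF, 2 mM, rt, dark), giving the silyl-protected macrocycle F2. HF·pyridine (THF, 0 °C) removes the silyl group and gives 28. This replaces catalytic light-driven turnover by a stoichiometric two-electron reductant and moves the desilylation behind the ring closure.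

Step 10 (metathesis in the presence of an allylic bromide). The fallback sets out from 22 and returns at 25. Compound 22 is esterified with 2-{[(4-methoxybenzyl)oxy]methyl}prop-2-enoic acid (C=C(COCc1ccc(OC)cc1)C(=O)O; DCC, DMAP, CH2Cl2) to the ether-protected acrylate F3. Ring-closing metathesis of this halogen-free diene with the same second-generation Grubbs catalyst gives the 4-methoxybenzyloxymethyl butenolide F4. DDQ (CH2Cl2/pH 7 buffer) frees the hydroxymethyl butenolide F5, and CBr4/PPh3 (Appel bromination, CH2Cl2, 0 °C) converts it into 25.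

Step 6 (slow C-alkylation of a stabilised ylide by an unactivated primary iodide). The fallback sets out from 15 and returns at 20. The sodium salt of triethyl phosphonoacetate (CCOC(=O)CP(=O)(OCC)OCC; NaH, DMSO, 50 °C) is alkylated with 15 to give the α-alkyl phosphonate F6. Horner–Wadsworth–Emmons reaction of it with 17 under Masamune–Roush conditions (LiCl, DBU, MeCN) gives 20; the minor Z isomer is removed by chromatography.

**Further compounds**
F1 | step 12 | (2E)-2-{(3E)-5-[(2S)-4-(bromomethyl)-5-oxo-2,5-dihydrofuran-2-yl]-4-methylpent-3-en-1-yl}-4-oxobut-2-en-1-yl (2E)-4-[(tert-butyldimethylsilyl)oxy]-2-methylbut-2-enoate | BrCC1=C[C@H](C/C(C)=C/CC/C(COC(=O)/C(C)=C/CO[Si](C)(C)C(C)(C)C)=C\C=O)OC1=O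
F2 | step 12 | [(3aS,4R,5E,9E,11aS)-4-hydroxy-10-methyl-3-methylidene-2-oxo-2,3,3a,4,7,8,11,11a-octahydrocyclodeca[b]furan-6-yl]methyl (2E)-4-[(tert-butyldimethylsilyl)oxy]-2-methylbut-2-enoate | C=C1C(=O)O[C@H]2C/C(C)=C/CC/C(COC(=O)/C(C)=C/CO[Si](C)(C)C(C)(C)C)=C\[C@@H](O)[C@H]12
F3 | step 10 | (3S,5E,9E)-9-({[(2E)-4-[(tert-butyldimethylsilyl)oxy]-2-methylbut-2-enoyl]oxy}methyl)-11,11-dimethoxy-5-methylundeca-1,5,9-trien-3-yl 2-{[(4-methoxybenzyl)oxy]methyl}prop-2-enoate | C=C[C@@H](OC(=O)C(=C)COCc1ccc(OC)cc1)C/C(C)=C/CC/C(COC(=O)/C(C)=C/CO[Si](C)(C)C(C)(C)C)=C\C(OC)OC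
F4 | step 10 | (2E)-4,4-dimethoxy-2-{(3E)-5-[(2S)-4-{[(4-methoxybenzyl)oxy]methyl}-5-oxo-2,5-dihydrofuran-2-yl]-4-methylpent-3-en-1-yl}but-2-en-1-yl (2E)-4-[(tert-butyldimethylsilyl)oxy]-2-methylbut-2-enoate | COc1ccc(COCC2=C[C@H](C/C(C)=C/CC/C(COC(=O)/C(C)=C/CO[Si](C)(C)C(C)(C)C)=C\C(OC)OC)OC2=O)cc1
F5 | step 10 | (2E)-2-{(3E)-5-[(2S)-4-(hydroxymethyl)-5-oxo-2,5-dihydrofuran-2-yl]-4-methylpent-3-en-1-yl}-4,4-dimethoxybut-2-en-1-yl (2E)-4-[(tert-butyldimethylsilyl)oxy]-2-methylbut-2-enoate | OCC1=C[C@H](C/C(C)=C/CC/C(COC(=O)/C(C)=C/CO[Si](C)(C)C(C)(C)C)=C\C(OC)OC)OC1=O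
F6 | step 6 | ethyl (5E,8S)-2-(diethoxyphosphoryl)-8-hydroxy-6-methyldeca-5,9-dienoate | C=C[C@@H](O)C/C(C)=C/CCC(C(=O)OCC)P(=O)(OCC)OCC
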